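**Plan** (target ring numbering: C1 = C–OAc, C2 = C–OMe, C3, C4 = C–OH, C5, C6 = carbon bearing the chain; C2′ = chain carbinol)
Retrosynthesis: C5=C6 is taken back to a C5 phenylselenide (syn-elimination) and C4–OH to a ketone; the ring is then cut at C5–C6 and C2–C3 in one [3+3] disconnection into benzyl acetoacetate (C3, C4, C5) and a C2–C1–C6 unit.
Enabling feature: O–C4 and O–C2 are 1,3-related across C3 with the chain on C6 (a 5-alkyl dihydroresorcinol pattern), and the C2′ oxygen is δ to C2, so C2, C1, C6, C1′ and C2′ can be held as a 2-benzyloxy α,β-unsaturated δ-lactone whose ring oxygen becomes the chain oxygen.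
Forward: (R)-epichlorohydrin is taken to the lactone (two epoxide openings, acylation, methylenation, ring-closing metathesis); one Michael–Claisen operation then builds the carbocycle; enol ether formation, debenzylation with decarboxylation, acetylation, selenenylation, ketone reduction and selenoxide elimination finish.
Stereochemistry: C2′ is bought; in the key step it sets C6 (trans addition) and C6 sets C1; C6 then directs the selenide at C5, which directs the hydride at C4; C5 and C6 are erased when the alkene forms.
C5=C6 is made last, after C4 is sp3, because a cyclohexa-2,5-dienone carrying H on C1 would aromatise.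

Key step: step 6

Remark: enolisable β-keto esters are drawn as one tautomer, and the configuration of an enolisable carbon between two carbonyl groups is left undefined.

Step 1
Reactants: 1 (R)-epichlorohydrin; 2 decylmagnesium bromide
Product: 4 (R)-2-undecyloxirane, via chlorohydrin 3 (not isolated)
Conditions: CuI (10 mol%), THF, −40 °C; then NaOH, H2O, 25 °C
Reagents that add atoms: decylmagnesium bromide, CCCCCCCCCC[Mg]Br
Why: Copper-catalysed Grignard opening of the epoxide at its CH2 terminus followed by Williamson ring closure of the chlorohydrin does not touch the stereocentre, so the (R)-epoxide should result.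

Step 2
Reactants: 4 (R)-2-undecyloxirane; 5 vinylmagnesium bromide
Product: 6 (R)-pentadec-1-en-4-ol
Conditions: CuI (10 mol%), THF, −30 to 0 °C; then aq. NH4Cl
Reagents that add atoms: vinylmagnesium bromide, C=C[Mg]Br
Why: Copper-catalysed SN2 opening of a terminal epoxide at the unsubstituted carbon gives the homoallylic alcohol with the C–O stereocentre unchanged.

Step 3
Reactants: 6 (R)-pentadec-1-en-4-ol; 7 2-(benzyloxy)acetyl chloride
Product: 8 (R)-pentadec-1-en-4-yl 2-(benzyloxy)acetate
Conditions: Et3N, DMAP (cat.), CH2Cl2, 0 to 25 °C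
Reagents that add atoms: 2-(benzyloxy)acetyl chloride, O=C(Cl)COCc1ccccc1
Why: DMAP-catalysed acylation of a secondary alcohol by an acid chloride proceeds with retention at the carbinol.

Step 4
Reactants: 8 (R)-pentadec-1-en-4-yl 2-(benzyloxy)acetate; 9 N,N-dimethylmethylideneammonium iodide (Eschenmoser's salt)
Product: 12 (R)-pentadec-1-en-4-yl 2-(benzyloxy)acrylate, via Mannich base 10 (not isolated), via ammonium iodide 11 (not isolated)
Conditions: LiN(SiMe3)2, THF, −78 °C; 9, −78 to 0 °C; then MeI, MeOH, 25 °C; then DBU, CH2Cl2, 25 °C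
Reagents that add atoms: N,N-dimethylmethylideneammonium iodide, C=[N+](C)C.[I-]
Why: Mannich reaction of the glycolate ester enolate, quaternisation and E1cB elimination is the classical α-methylenation of esters and does not involve the carbinol stereocentre.

Step 5
Reactants: 12 (R)-pentadec-1-en-4-yl 2-(benzyloxy)acrylate
Product: 13 (6R)-3-(benzyloxy)-6-undecyl-5,6-dihydro-2H-pyran-2-one
Conditions: second-generation Grubbs catalyst (10 mol%), toluene, 80 °C
Reagents that add atoms: none
Why: Ring-closing metathesis of an acrylate-type ester with a terminal alkene closes the six-membered unsaturated lactone with loss of ethylene; the catalyst loads on the terminal alkene and 2-alkoxyacrylates are known to take part in ring-closing metathesis.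

Step 6
Reactants: 13 (6R)-3-(benzyloxy)-6-undecyl-5,6-dihydro-2H-pyran-2-one; 14 benzyl acetoacetate
Product: 16 benzyl (5S,6S)-5-(benzyloxy)-2-hydroxy-6-[(2R)-2-hydroxytridecyl]-4-oxocyclohex-1-ene-1-carboxylate, via Michael adduct 15 (not isolated)
Conditions: t-BuOK (0.1 equiv), THF, 0 °C; then t-BuOK (1.9 equiv), t-BuOH–THF, 50 °C; then 1 M HCl
Reagents that add atoms: benzyl acetoacetate, CC(=O)CC(=O)OCc1ccccc1
Why: Proposed new method: catalytic tert-butoxide forms the enolate of 14, whose C2 adds to the β-carbon of lactone 13 (C5–C6 bond, Michael addition); the lactone enolate is protonated at the benzyloxy carbon, and with more base the methyl ketone enolate attacks the lactone carbonyl (C2–C3 bond, Claisen condensation) through an oxabicyclo[3.3.1]nonane tetrahedral intermediate, whose collapse expels the ring oxygen as the C2′ alkoxide and leaves the stabilised 1,3-dione enolate that pulls the reversible Michael step forward. The closest known reaction types are the Michael–Claisen (Michael–Dieckmann) synthesis of cyclohexane-1,3-diones from acetoacetates and α,β-unsaturated esters and the trans-selective conjugate addition of stabilised carbanions to 6-substituted 5,6-dihydropyran-2-ones; what has not been shown is their merger on a 2-alkoxy unsaturated lactone that the Claisen step opens. The carbocycle closes by 6-exo-trig attack of the enolate carbon on the lactone C=O. C6 is set by axial attack on the half-chair lactone anti to the equatorial undecyl group, and C1 by protonation (and equilibration) trans to the new C6 substituent, which in the carbocycle places the benzyloxy group cis to the side chain; C2′ is only released. The step needs addition through C2 of 14 and acylation through its methyl group: the methyl carbon is the only one that reaches the lactone carbonyl in a six-membered ring, the bridged transition state needs the new substituent axial, which only the trans adduct reaches with undecyl equatorial, and holding the base at two equivalents leaves the freed alkoxide protonated by the acidic product so that it should not lactonise onto the benzyl ester.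

Step 7
Reactants: 16 benzyl (5S,6S)-5-(benzyloxy)-2-hydroxy-6-[(2R)-2-hydroxytridecyl]-4-oxocyclohex-1-ene-1-carboxylate; 17 trimethyl orthoformate
Product: 18 benzyl (5S,6S)-5-(benzyloxy)-2-hydroxy-6-[(2R)-2-hydroxytridecyl]-4-methoxycyclohexa-1,3-diene-1-carboxylate
Conditions: HC(OMe)3, MeOH, CSA (cat.), 0 to 25 °C; then Et3N
Reagents that add atoms: trimethyl orthoformate, COC(OC)OC
Why: Acid-catalysed enol ether formation of a cyclic 1,3-dione (vinylogous esterification) under equilibrating conditions should put the methoxy group on C2, because only then does the C4 carbonyl stay enolised toward C5 and hydrogen-bonded to the benzyl ester; no stereocentre is formed, and the C1 benzyloxy group pseudo-axial and cis to the chain is also the arrangement that avoids A(1,2) strain with the new methoxy group.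

Step 8
Reactants: 18 benzyl (5S,6S)-5-(benzyloxy)-2-hydroxy-6-[(2R)-2-hydroxytridecyl]-4-methoxycyclohexa-1,3-diene-1-carboxylate
Product: 20 (4S,5S)-4-hydroxy-5-[(2R)-2-hydroxytridecyl]-3-methoxycyclohex-2-en-1-one, via keto acid 19 (not isolated)
Conditions: H2 (1 atm), Pd/C, EtOAc, 25 then 40 °C
Reagents that add atoms: none
Why: Hydrogenolysis of the benzyl ester and the benzyl ether followed by spontaneous decarboxylation of the β-keto acid is the standard unmasking of a benzyl acetoacetate unit; the push–pull C=C of the vinylogous ester is inert and no stereocentre is touched.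

Step 9
Reactants: 20 (4S,5S)-4-hydroxy-5-[(2R)-2-hydroxytridecyl]-3-methoxycyclohex-2-en-1-one; 21 acetic anhydride
Product: 22 (1S,6S)-6-[(2R)-2-acetoxytridecyl]-2-methoxy-4-oxocyclohex-2-en-1-yl acetate
Conditions: Ac2O, pyridine, DMAP (cat.), CH2Cl2, 0 °C
Reagents that add atoms: acetic anhydride, CC(=O)OC(C)=O
Why: DMAP-catalysed acetylation esterifies both secondary alcohols with retention, and doing so while C4 is still a ketone is what later leaves the C4 hydroxyl as the only free one.

Step 10
Reactants: 22 (1S,6S)-6-[(2R)-2-acetoxytridecyl]-2-methoxy-4-oxocyclohex-2-en-1-yl acetate; 23 benzeneselenenyl chloride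
Product: 25 (1S,5S,6R)-6-[(2R)-2-acetoxytridecyl]-2-methoxy-4-oxo-5-(phenylselanyl)cyclohex-2-en-1-yl acetate, via silyl dienol ether 24 (not isolated)
Conditions: Me3SiOTf, Et3N, CH2Cl2, 0 °C; then PhSeCl, −78 °C
Reagents that add atoms: benzeneselenenyl chloride, Cl[Se]c1ccccc1
Why: Soft enolisation at the α′-CH2 gives the cross-conjugated 2-silyloxydiene without harming the acetates, and electrophilic α-selenenylation of this silyl enol ether should place PhSe on C5 trans to the neighbouring C6 side chain, hence cis to C6–H.

Step 11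
Reactants: 25 (1S,5S,6R)-6-[(2R)-2-acetoxytridecyl]-2-methoxy-4-oxo-5-(phenylselanyl)cyclohex-2-en-1-yl acetate
Product: 26 (1S,4R,5S,6R)-6-[(2R)-2-acetoxytridecyl]-4-hydroxy-2-methoxy-5-(phenylselanyl)cyclohex-2-en-1-yl acetate
Conditions: LiBH(s-Bu)3 (1.1 equiv), THF, −78 °C; then aq. NaHCO3
Reagents that add atoms: none
Why: 1,2-Reduction of the α-selanyl ketone by a bulky trialkylborohydride should occur from the face opposite the adjacent PhSe group, giving the cis β-hydroxy selenide, in which OH is trans to the C1 acetate; conjugate reduction is blocked by the β-methoxy group.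

Step 12
Reactants: 26 (1S,4R,5S,6R)-6-[(2R)-2-acetoxytridecyl]-4-hydroxy-2-methoxy-5-(phenylselanyl)cyclohex-2-en-1-yl acetate
Product: 28 (1S,4S)-6-[(2R)-2-acetoxytridecyl]-4-hydroxy-2-methoxycyclohexa-2,5-dien-1-yl acetate, via selenoxide 27 (not isolated)
Conditions: H2O2 (30%), pyridine, CH2Cl2, 0 to 25 °C
Reagents that add atoms: none
Why: Selenide oxidation and selenoxide syn-elimination at or below room temperature under pyridine buffering should form C5=C6 toward the cis C6–H (C4–H is trans to selenium, and β-hydroxy selenoxides eliminate away from the carbinol carbon), leaving both ring stereocentres untouched.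

Compound list
1 | (R)-epichlorohydrin | ClC[C@H]1CO1 | starting material
2 | decylmagnesium bromide | CCCCCCCCCC[Mg]Br | starting material
3 | (R)-1-chlorotridecan-2-ol (present as its bromomagnesium alkoxide) | ClC[C@H](O)CCCCCCCCCCC | intermediate
4 | (R)-2-undecyloxirane | CCCCCCCCCCC[C@@H]1CO1 | intermediate
5 | vinylmagnesium bromide | C=C[Mg]Br | starting material
6 | (R)-pentadec-1-en-4-ol | CCCCCCCCCCC[C@H](CC=C)O | intermediate
7 | 2-(benzyloxy)acetyl chloride | O=C(Cl)COCc1ccccc1 | starting material
8 | (R)-pentadec-1-en-4-yl 2-(benzyloxy)acetate | CCCCCCCCCCC[C@H](CC=C)OC(=O)COCc1ccccc1 | intermediate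
9 | N,N-dimethylmethylideneammonium iodide (Eschenmoser's salt) | C=[N+](C)C.[I-] | starting material
10 | (R)-pentadec-1-en-4-yl 2-(benzyloxy)-3-(dimethylamino)propanoate (both C2 epimers) | CCCCCCCCCCC[C@H](CC=C)OC(=O)C(CN(C)C)OCc1ccccc1 | intermediate
11 | 2-(benzyloxy)-N,N,N-trimethyl-3-oxo-3-{[(4R)-pentadec-1-en-4-yl]oxy}propan-1-aminium iodide | CCCCCCCCCCC[C@H](CC=C)OC(=O)C(C[N+](C)(C)C)OCc1ccccc1.[I-] | intermediate
12 | (R)-pentadec-1-en-4-yl 2-(benzyloxy)acrylate | CCCCCCCCCCC[C@H](CC=C)OC(=O)C(=C)OCc1ccccc1 | intermediate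
13 | (6R)-3-(benzyloxy)-6-undecyl-5,6-dihydro-2H-pyran-2-one | CCCCCCCCCCC[C@@H]1CC=C(OCc2ccccc2)C(=O)O1 | intermediate
14 | benzyl acetoacetate (benzyl 3-oxobutanoate) | CC(=O)CC(=O)OCc1ccccc1 | starting material
15 | benzyl 2-[(3S,4S,6R)-3-(benzyloxy)-2-oxo-6-undecyloxan-4-yl]-3-oxobutanoate (C2 of the butanoate undefined) | CCCCCCCCCCC[C@@H]1C[C@@H](C(C(C)=O)C(=O)OCc2ccccc2)[C@H](OCc2ccccc2)C(=O)O1 | intermediate
16 | benzyl (5S,6S)-5-(benzyloxy)-2-hydroxy-6-[(2R)-2-hydroxytridecyl]-4-oxocyclohex-1-ene-1-carboxylate (enol form of the 2,4-dioxo ester) | CCCCCCCCCCC[C@H](C[C@H]1C(C(=O)OCc2ccccc2)=C(O)CC(=O)[C@H]1OCc3ccccc3)O | intermediate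
17 | trimethyl orthoformate | COC(OC)OC | starting material
18 | benzyl (5S,6S)-5-(benzyloxy)-2-hydroxy-6-[(2R)-2-hydroxytridecyl]-4-methoxycyclohexa-1,3-diene-1-carboxylate | CCCCCCCCCCC[C@H](C[C@H]1C(C(=O)OCc2ccccc2)=C(O)C=C(OC)[C@H]1OCc3ccccc3)O | intermediate
19 | (5S,6S)-5-hydroxy-6-[(2R)-2-hydroxytridecyl]-4-methoxy-2-oxocyclohex-3-ene-1-carboxylic acid (C1 undefined) | CCCCCCCCCCC[C@H](C[C@H]1C(C(=O)O)C(=O)C=C(OC)[C@H]1O)O | intermediate
20 | (4S,5S)-4-hydroxy-5-[(2R)-2-hydroxytridecyl]-3-methoxycyclohex-2-en-1-one | CCCCCCCCCCC[C@H](C[C@H]1CC(=O)C=C(OC)[C@H]1O)O | intermediate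
21 | acetic anhydride | CC(=O)OC(C)=O | starting material
22 | (1S,6S)-6-[(2R)-2-acetoxytridecyl]-2-methoxy-4-oxocyclohex-2-en-1-yl acetate | CCCCCCCCCCC[C@H](C[C@H]1CC(=O)C=C(OC)[C@H]1OC(C)=O)OC(C)=O | intermediate
23 | benzeneselenenyl chloride | Cl[Se]c1ccccc1 | starting material
24 | (1S,6S)-6-[(2R)-2-acetoxytridecyl]-2-methoxy-4-[(trimethylsilyl)oxy]cyclohexa-2,4-dien-1-yl acetate | CCCCCCCCCCC[C@H](C[C@H]1C=C(O[Si](C)(C)C)C=C(OC)[C@H]1OC(C)=O)OC(C)=O | intermediate
25 | (1S,5S,6R)-6-[(2R)-2-acetoxytridecyl]-2-methoxy-4-oxo-5-(phenylselanyl)cyclohex-2-en-1-yl acetate | CCCCCCCCCCC[C@H](C[C@H]1[C@H]([Se]c2ccccc2)C(=O)C=C(OC)[C@H]1OC(C)=O)OC(C)=O | intermediate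
26 | (1S,4R,5S,6R)-6-[(2R)-2-acetoxytridecyl]-4-hydroxy-2-methoxy-5-(phenylselanyl)cyclohex-2-en-1-yl acetate | CCCCCCCCCCC[C@H](C[C@H]1[C@H]([Se]c2ccccc2)[C@H](O)C=C(OC)[C@H]1OC(C)=O)OC(C)=O | intermediate
27 | selenoxide of 26 (phenylseleninyl group at C5, configuration at selenium undefined) | CCCCCCCCCCC[C@H](C[C@H]1[C@H]([Se](=O)c2ccccc2)[C@H](O)C=C(OC)[C@H]1OC(C)=O)OC(C)=O | intermediate
28 | (1S,4S)-6-[(2R)-2-acetoxytridecyl]-4-hydroxy-2-methoxycyclohexa-2,5-dien-1-yl acetate | CCCCCCCCCCC[C@H](CC1=C[C@H](O)C=C(OC)[C@H]1OC(C)=O)OC(C)=O | target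

Total step count: 12. Longest linear sequence: 12 steps (from (R)-epichlorohydrin).

Steps most likely to fail

1. Step 6 (proposed new method). What may go wrong: conjugate addition to the donor-substituted 2-alkoxy enoate is slow, so base-induced ring-opening elimination of the lactone competes; C1 epimerises by enolisation after ring closure; the freed alkoxide lactonises onto the benzyl ester. Fallback with known chemistry, setting out from 13 and returning at 16: the two bond formations are separated. Compounds 13 and 14 with catalytic DBU in THF give the Michael adduct 15, now isolated (stabilised carbanions are known to add trans to the C6 substituent of such lactones). BnOLi in THF opens the lactone and t-BuMe2SiOTf with 2,6-lutidine caps the freed alcohol to give dibenzyl (3S,4S)-2-acetyl-4-(benzyloxy)-3-[(2R)-2-{[tert-butyl(dimethyl)silyl]oxy}tridecyl]pentanedioate F1. t-BuOK in THF then closes the ring by the ordinary Claisen condensation of a methyl ketone onto an acyclic ester, the second half of the classical Michael–Claisen dione synthesis, to give benzyl (5S,6S)-5-(benzyloxy)-6-[(2R)-2-{[tert-butyl(dimethyl)silyl]oxy}tridecyl]-2-hydroxy-4-oxocyclohex-1-ene-1-carboxylate F2. HF·pyridine removes the silyl group and returns 16.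

2. Step 11. What may go wrong: the hydride is delivered syn to selenium (axial attack, giving the C4 epimer and finally the cis-1,4 isomer), or the acetates are reduced because the vinylogous ester carbonyl is a weak electrophile. Fallback, setting out from 25 and returning at 26: substrate control is replaced by catalyst control in a Corey–Bakshi–Shibata reduction with (S)-2-methyl-CBS-oxazaborolidine (20 mol%) and catecholborane in toluene at −78 °C, with the selenium-bearing C5 taken as the large group. These conditions leave acetates alone, and the fallback makes no compound outside the list (none, F0).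

3. Step 5. What may go wrong: ring closure onto the hindered, donor-substituted 1,1-disubstituted alkene is slow, so catalyst decay and intermolecular metathesis of the terminal alkene take over. Fallback, setting out from 6 and returning at 13: the ring is closed on an unsubstituted acrylate and the oxygen is added afterwards. Acryloyl chloride and Et3N give (R)-pentadec-1-en-4-yl acrylate F3. Ring-closing metathesis with the second-generation Grubbs catalyst gives (6R)-6-undecyl-5,6-dihydro-2H-pyran-2-one F4. OsO4 (cat.) with N-methylmorpholine N-oxide dihydroxylates anti to the undecyl group to give (3R,4R,6R)-3,4-dihydroxy-6-undecyloxan-2-one F5. Ag2O and BnBr benzylate the more acidic C3 hydroxyl to give (3R,4R,6R)-3-(benzyloxy)-4-hydroxy-6-undecyloxan-2-one F6. MsCl and Et3N, then DBU, eliminate the C4 mesylate (E1cB) and return 13.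

Further compounds
F1 | step 6 | dibenzyl (3S,4S)-2-acetyl-4-(benzyloxy)-3-[(2R)-2-{[tert-butyl(dimethyl)silyl]oxy}tridecyl]pentanedioate | CCCCCCCCCCC[C@@H](O[Si](C)(C)C(C)(C)C)C[C@@H](C(C(C)=O)C(=O)OCc1ccccc1)[C@H](OCc1ccccc1)C(=O)OCc1ccccc1
F2 | step 6 | benzyl (5S,6S)-5-(benzyloxy)-6-[(2R)-2-{[tert-butyl(dimethyl)silyl]oxy}tridecyl]-2-hydroxy-4-oxocyclohex-1-ene-1-carboxylate | CCCCCCCCCCC[C@H](C[C@H]1C(C(=O)OCc2ccccc2)=C(O)CC(=O)[C@H]1OCc3ccccc3)O[Si](C)(C)C(C)(C)C
F0 | step 11 | none | none
F3 | step 5 | (R)-pentadec-1-en-4-yl acrylate | CCCCCCCCCCC[C@H](CC=C)OC(=O)C=C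
F4 | step 5 | (6R)-6-undecyl-5,6-dihydro-2H-pyran-2-one | CCCCCCCCCCC[C@@H]1CC=CC(=O)O1
F5 | step 5 | (3R,4R,6R)-3,4-dihydroxy-6-undecyloxan-2-one | CCCCCCCCCCC[C@@H]1C[C@@H](O)[C@@H](O)C(=O)O1
F6 | step 5 | (3R,4R,6R)-3-(benzyloxy)-4-hydroxy-6-undecyloxan-2-one | CCCCCCCCCCC[C@@H]1C[C@@H](O)[C@@H](OCc2ccccc2)C(=O)O1
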